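**Retrosynthetic overview** (carotenoid numbering: ring C1–C6, chain C7…C15, C15'…C12')
1. C11=C12 by Wittig: the target comes from C15 furanoid enal 15 and C10 hydroxy-phosphonium salt 18, which is made from the C10-dialdehyde 16.
2. Enal 15 comes from the acyclic 1,7-enyne triol 12, with both rings closed in one pot. The cyclohexane forms first (C1–C6, Pd–H reductive enyne cyclisation, which also creates the gem-dimethyl group and the Z C6=C7). The dihydrofuran forms second (O–C5, capture of the C5 allyl cation by the C8–OH).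
3. Stereochemistry: C3 and C8 are set by catalysts. C5 is relayed from C8 by A1,3 strain. The racemic C5 carbinol is erased on ionisation.
4. Triol 12 comes from alkyne 6 and enal 10. Alkyne 6 comes from 4-hydroxybutan-2-one, ethynyl Grignard and methallyl chloride. Enal 10 comes from propanal and glyoxal mono-acetal.

Assumption: ligand antipodes are named for the sense of induction wanted (checked by Mosher ester; if the mirror carbinol forms, the other antipode is used), and 16 is bought as the industrial C10-dialdehyde.

**Step 1**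
Reactants: 1 4-hydroxybutan-2-one; 2 ethynylmagnesium bromide
Product: 3 3-methylpent-4-yne-1,3-diol (racemic)
Conditions: 2 (2.3 equiv), THF, −20 → 0 °C; aq NH4Cl
Reagents that add atoms: none
Why: Grignard 1,2-addition to the methyl ketone (the first equivalent is spent on the OH); the tertiary carbinol (future C5) is left racemic on purpose because step 5 ionises and re-sets this centre.

**Step 2**
Reactants: 3 3-methylpent-4-yne-1,3-diol; 4 3-chloro-2-methylprop-1-ene
Product: 6 (5S)-3,7-dimethyloct-7-en-1-yne-3,5-diol (both C3 epimers), via hydroxy-ynal 5 (not isolated)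
Conditions: [Ir(cod)Cl]2 (2.5 mol %), (S)-SEGPHOS (5 mol %), 4-cyano-3-nitrobenzoic acid (10 mol %), K3PO4 (1 equiv), THF, 70 °C
Reagents that add atoms: none
Why: Iridium-catalysed transfer-hydrogenative carbonyl methallylation (Krische type): only the primary alcohol is dehydrogenated, and the chiral π-methallyl-iridium traps aldehyde 5 at once through a closed chair transition state, so the ligand sets carotenoid C3 as S and the labile β-hydroxy aldehyde never builds up.

**Step 3**
Reactants: 7 2,2-dimethoxyacetaldehyde; 8 propanal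
Product: 10 (2E)-4,4-dimethoxy-2-methylbut-2-enal, via aldol adduct 9 (not isolated)
Conditions: piperidine/AcOH (10 mol %), toluene, 70 °C, slow addition of 8
Reagents that add atoms: none
Why: Crossed aldol condensation in which only propanal can enolise and the mono-acetal of glyoxal is the better acceptor; E1cB loss of water gives the thermodynamic E-enal.

**Step 4**
Reactants: 6 (5S)-3,7-dimethyloct-7-en-1-yne-3,5-diol; 10 (2E)-4,4-dimethoxy-2-methylbut-2-enal
Product: 12 (2E,4S,9S)-1,1-dimethoxy-3,7,11-trimethyldodeca-2,11-dien-5-yne-4,7,9-triol (both C7 epimers), via methylzinc alkynylide 11 (not isolated)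
Conditions: Me2Zn (3.5 equiv), (R,R)-ProPhenol (20 mol %), Ph3P=O (40 mol %), toluene, 4 °C; aq NH4Cl
Reagents that add atoms: none
Why: Zn-ProPhenol catalysed asymmetric alkynylation of an α-branched enal; the dinuclear zinc pocket delivers the alkynyl group to the Re face and sets carotenoid C8 (descriptor S here, R once C7 becomes an alkene carbon).

**Step 5** (key step)
Reactants: 12 (2E,4S,9S)-1,1-dimethoxy-3,7,11-trimethyldodeca-2,11-dien-5-yne-4,7,9-triol
Product: 15 (2E)-3-[(2R,6S,7aR)-6-hydroxy-4,4,7a-trimethyl-2,4,5,6,7,7a-hexahydro-1-benzofuran-2-yl]but-2-enal, via Z-ene-triol acetal 13 (not isolated), via Z-ene-triol enal 14 (not isolated)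
Conditions: Pd2(dba)3·CHCl3 (5 mol %), P(o-tol)3 (20 mol %), HCO2H (1.5 equiv), dry toluene, 25–40 °C; then THF, H2O (2 equiv), CSA (10 mol %), 0 °C, same flask
Reagents that add atoms: water, O
Why: Proposed new method: H–Pd–O2CH adds syn across the alkyne (H to C7, Pd to C6, steered by the tethered alkene), the vinyl-palladium closes the cyclohexane by 6-exo carbopalladation of the 1,1-disubstituted alkene (quaternary C1), and the resulting alkyl-palladium, which has no β-hydrogen, loses CO2 and reductively eliminates to the second C1 methyl, so syn addition places C8 cis to C5 in 13; acid then unmasks the enal (which blocks ionisation at C8) and ionises the tertiary allylic C5–OH of both C5 epimers to one planar allyl cation, which the retained C8–OH captures from the face that keeps C8–H rather than the butenal arm next to the C5 methyl (A1,3 strain), giving 5R from 8R with the side chain trans to that methyl; the closest known reactions are the palladium-hydride reductive cyclisation of 1,6- and 1,7-enynes with silane or formic acid and the acid cyclodehydration of (Z)-2-ene-1,4-diols to 2,5-dihydrofurans.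

**Step 6**
Reactants: 16 (2E,4E,6E)-2,7-dimethylocta-2,4,6-trienedial
Product: 17 (2E,4E,6E)-2,7-dimethylocta-2,4,6-triene-1,8-diol
Conditions: NaBH4, MeOH/THF, 0 °C
Reagents that add atoms: none
Why: Borohydride 1,2-reduction of both conjugated aldehydes; no stereocentre is involved and the E-triene is untouched.

**Step 7**
Reactants: 17 (2E,4E,6E)-2,7-dimethylocta-2,4,6-triene-1,8-diol
Product: 18 [(2E,4E,6E)-8-hydroxy-2,7-dimethylocta-2,4,6-trien-1-yl]triphenylphosphonium bromide
Conditions: PPh3·HBr (0.5 equiv relative to 17), MeOH/CH2Cl2, 0 °C → rt; excess 17 recovered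
Reagents that add atoms: triphenylphosphine hydrobromide, [Br-].[PH+](c1ccccc1)(c1ccccc1)c1ccccc1
Why: Standard polyene phosphonium salt formation (SN1-type substitution of an allylic alcohol); excess diol holds the reaction at the mono-salt, and attack at the chain end keeps the all-E triene conjugated.

**Step 8**
Reactants: 15 (2E)-3-[(2R,6S,7aR)-6-hydroxy-4,4,7a-trimethyl-2,4,5,6,7,7a-hexahydro-1-benzofuran-2-yl]but-2-enal; 18 [(2E,4E,6E)-8-hydroxy-2,7-dimethylocta-2,4,6-trien-1-yl]triphenylphosphonium bromide
Product: 20 (3S,5R,8R)-5,8-epoxy-5,8-dihydro-12'-apo-β-carotene-3,12'-diol, via oxido-ylide 19 (not isolated)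
Conditions: 18 (1.2 equiv), NaHMDS (2.4 equiv), THF, −78 °C; then 15, −78 → 0 °C; H2O; warm in heptane/EtOAc (60 °C, dark) to convert 11Z into 11E
Reagents that add atoms: none
Why: Wittig olefination with a semi-stabilised trienyl ylide builds C11=C12; the preformed ylide at −78 °C avoids γ-deprotonation at C8–H of 15, the hindered 11Z isomer relaxes thermally to all-E, and no stereocentre is touched.

**Compound list**
1 | 4-hydroxybutan-2-one | CC(=O)CCO | starting material
2 | ethynylmagnesium bromide | C#C[Mg]Br | starting material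
3 | 3-methylpent-4-yne-1,3-diol (racemic) | C#CC(C)(O)CCO | intermediate
4 | 3-chloro-2-methylprop-1-ene | CC(=C)CCl | starting material
5 | 3-hydroxy-3-methylpent-4-ynal | C#CC(C)(O)CC=O | intermediate
6 | (5S)-3,7-dimethyloct-7-en-1-yne-3,5-diol (both C3 epimers) | C#CC(C)(O)C[C@@H](O)CC(C)=C | intermediate
7 | 2,2-dimethoxyacetaldehyde | COC(OC)C=O | starting material
8 | propanal | CCC=O | starting material
9 | 3-hydroxy-4,4-dimethoxy-2-methylbutanal | COC(OC)C(O)C(C)C=O | intermediate
10 | (2E)-4,4-dimethoxy-2-methylbut-2-enal | COC(OC)/C=C(\C)C=O | intermediate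
11 | tris(methylzinc) derivative of 6 (C-alkynylide, two O-alkoxides) | C[Zn]C#CC(C)(O[Zn]C)C[C@@H](O[Zn]C)CC(C)=C | intermediate
12 | (2E,4S,9S)-1,1-dimethoxy-3,7,11-trimethyldodeca-2,11-dien-5-yne-4,7,9-triol (both C7 epimers) | COC(OC)/C=C(\C)[C@H](O)C#CC(C)(O)C[C@@H](O)CC(C)=C | intermediate
13 | (2E,4R,5Z)-5-[(4S)-2,4-dihydroxy-2,6,6-trimethylcyclohexylidene]-1,1-dimethoxy-3-methylpent-2-en-4-ol | COC(OC)/C=C(\C)[C@H](O)/C=C1\C(C)(O)C[C@@H](O)CC1(C)C | intermediate
14 | (2E,4R,5Z)-5-[(4S)-2,4-dihydroxy-2,6,6-trimethylcyclohexylidene]-4-hydroxy-3-methylpent-2-enal | O=C/C=C(\C)[C@H](O)/C=C1\C(C)(O)C[C@@H](O)CC1(C)C | intermediate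
15 | (2E)-3-[(2R,6S,7aR)-6-hydroxy-4,4,7a-trimethyl-2,4,5,6,7,7a-hexahydro-1-benzofuran-2-yl]but-2-enal | O=C/C=C(\C)[C@H]1C=C2C(C)(C)C[C@H](O)C[C@@]2(C)O1 | intermediate
16 | (2E,4E,6E)-2,7-dimethylocta-2,4,6-trienedial | O=C/C(C)=C/C=C/C=C(\C)C=O | starting material
17 | (2E,4E,6E)-2,7-dimethylocta-2,4,6-triene-1,8-diol | OC/C(C)=C/C=C/C=C(\C)CO | intermediate
18 | [(2E,4E,6E)-8-hydroxy-2,7-dimethylocta-2,4,6-trien-1-yl]triphenylphosphonium bromide | [Br-].OC/C(C)=C/C=C/C=C(\C)C[P+](c1ccccc1)(c1ccccc1)c1ccccc1 | intermediate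
19 | sodium oxido-ylide of 18 | [Na+].[O-]C/C(C)=C/C=C/C=C(\C)[CH-][P+](c1ccccc1)(c1ccccc1)c1ccccc1 | intermediate
20 | (3S,5R,8R)-5,8-epoxy-5,8-dihydro-12'-apo-β-carotene-3,12'-diol = (2E,4E,6E,8E,10E)-11-[(2R,6S,7aR)-6-hydroxy-4,4,7a-trimethyl-2,4,5,6,7,7a-hexahydro-1-benzofuran-2-yl]-2,7-dimethyldodeca-2,4,6,8,10-pentaen-1-ol | CC(/C=C/C=C(\C)[C@H]1C=C2C(C)(C)C[C@H](O)C[C@@]2(C)O1)=C\C=C\C=C(/C)CO | target

**Total step count:** 8. **Longest linear sequence:** 5 (steps 1, 2, 4, 5, 8).

**The three steps most likely to fail**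

Step 5. The hindered C6–C1 carbopalladation may lose to alkene isomerisation or to simple hydropalladation of the alkyne. The fallback sets out from 12 and comes back at 15, and it closes ring A by a radical instead. Fe(acac)3/PhSiH3 in EtOH transfers a hydrogen atom to the 1,1-disubstituted alkene. The tertiary C1 radical then adds 6-exo-dig to C6, and the vinyl radical takes up H from either side. Compound 13 is therefore formed together with (2E,4R,5E)-5-[(4S)-2,4-dihydroxy-2,6,6-trimethylcyclohexylidene]-1,1-dimethoxy-3-methylpent-2-en-4-ol F1. The wet-acid treatment of step 5 is run on this mixture. F1 joins the same manifold because the tertiary allylic alcohol transposes reversibly from C5 to C7, which frees rotation about C6–C7. Only the Z-cation can close, so both isomers end up as 15.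

Step 2. The terminal alkyne may poison the iridium hydride, or the transient aldehyde 5 may undergo retro-aldol cleavage. The fallback sets out from 3 and comes back at 6. The redox-neutral coupling is replaced by oxidation followed by a stoichiometric chiral borane. TEMPO/PhI(OAc)2 gives isolated 5. B-methallyl-diisopinocampheylborane at −78 °C, with NaBO3 work-up, then gives 6. New compounds: none F0.

Step 4. The free hydroxyl groups of 6 may erode the enantioselectivity of the zinc catalyst. The fallback sets out from 6 (with 10) and comes back at 12, and it sets C8 by ketone reduction instead of by addition. The lithium trianion of 6 (n-BuLi, 3 equiv, −78 °C) adds to 10 to give (2E,9S)-1,1-dimethoxy-3,7,11-trimethyldodeca-2,11-dien-5-yne-4,7,9-triol (C4 epimer mixture) F2. MnO2 oxidises only the propargylic and allylic carbinol, giving (2E,9S)-7,9-dihydroxy-1,1-dimethoxy-3,7,11-trimethyldodeca-2,11-dien-5-yn-4-one F3. Noyori transfer hydrogenation (Ru-TsDPEN, i-PrOH) of this alkynyl ketone then gives 12.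

**Further compounds**
F1 | step 5 | (2E,4R,5E)-5-[(4S)-2,4-dihydroxy-2,6,6-trimethylcyclohexylidene]-1,1-dimethoxy-3-methylpent-2-en-4-ol | COC(OC)/C=C(\C)[C@H](O)/C=C1/C(C)(O)C[C@@H](O)CC1(C)C
F0 | step 2 | none | none
F2 | step 4 | (2E,9S)-1,1-dimethoxy-3,7,11-trimethyldodeca-2,11-dien-5-yne-4,7,9-triol (C4 epimer mixture) | COC(OC)/C=C(\C)C(O)C#CC(C)(O)C[C@@H](O)CC(C)=C
F3 | step 4 | (2E,9S)-7,9-dihydroxy-1,1-dimethoxy-3,7,11-trimethyldodeca-2,11-dien-5-yn-4-one | COC(OC)/C=C(\C)C(=O)C#CC(C)(O)C[C@@H](O)CC(C)=C
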